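## Retrosynthetic overview
- The target is opened to a constitutional isomer: a 2'-hydroxychalcone whose ring B carries an aryl 1,1-dimethylpropargyl ether. This cuts the aryl–CH= bond of the 2H-pyran and the O1–C2 bond of the pyranone together.
- Forward, in one flask: Au(I) 6-endo hydroarylation closes the 2,2-dimethyl-2H-pyran first. A cinchona thiourea then closes the pyranone by enantioselective oxa-Michael addition, and C2 (S) is set in the last bond formed.
- The chalcone comes from a protecting-group-free Claisen–Schmidt union of 3-prenylresacetophenone with 3-prenyl-4-(1,1-dimethylpropargyloxy)benzaldehyde.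
- Both halves come from 2,4-dihydroxyacetophenone and 4-hydroxybenzaldehyde by aqueous phenoxide C-prenylation. The two benzene rings are bought.

Assumption: one of the two pseudo-enantiomeric thioureas is taken to give the 2S product, by analogy with related cinchona-thiourea flavanone closures; whichever delivers it is used, and CD or chiral HPLC of the first run checks the sense.

## Route

Step 1
Reactants: 1 2,4-dihydroxyacetophenone; 2 prenyl bromide (1-bromo-3-methylbut-2-ene)
Product: 3 1-[2,4-dihydroxy-3-(3-methylbut-2-enyl)phenyl]ethanone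
Conditions: KOH (1.1 equiv), H2O, 0 °C → rt, 16 h; chromatography
Reagents that add atoms: prenyl bromide (2), CC(C)=CCBr
Why: In water the phenoxide oxygen is heavily solvated, so the soft allylic bromide is attacked by the doubly activated C3 between the two oxygens (phenoxide C-alkylation, "nuclear prenylation"), and the modest yield of the 3-prenyl ketone is separated from the O-prenyl and 5-prenyl isomers; no stereocenter is formed.

Step 2
Reactants: 4 4-hydroxybenzaldehyde; 2 prenyl bromide
Product: 5 4-hydroxy-3-(3-methylbut-2-enyl)benzaldehyde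
Conditions: KOH (1.1 equiv), H2O, rt, 24 h; chromatography
Reagents that add atoms: prenyl bromide (2), CC(C)=CCBr
Why: This is the same aqueous phenoxide C-alkylation, here at the ortho carbon because the para position is blocked by CHO, and limiting the bromide holds back the 3,5-diprenyl product; no stereocenter is formed.

Step 3
Reactants: 5 4-hydroxy-3-(3-methylbut-2-enyl)benzaldehyde; 6 3-chloro-3-methylbut-1-yne
Product: 7 3-(3-methylbut-2-enyl)-4-[(2-methylbut-3-yn-2-yl)oxy]benzaldehyde
Conditions: K2CO3 (2 equiv), KI (cat.), CuI (cat.), MeCN, 60 °C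
Reagents that add atoms: 3-chloro-3-methylbut-1-yne (6), C#CC(C)(C)Cl
Why: Copper-assisted Williamson-type O-alkylation with a tertiary propargylic chloride (through a copper acetylide/allenylidene species) gives the tertiary aryl propargyl ether well below the temperature at which it rearranges, and the aldehyde and the prenyl group are inert.

Step 4
Reactants: 3 1-[2,4-dihydroxy-3-(3-methylbut-2-enyl)phenyl]ethanone; 7 3-(3-methylbut-2-enyl)-4-[(2-methylbut-3-yn-2-yl)oxy]benzaldehyde
Product: 8 (E)-1-[2,4-dihydroxy-3-(3-methylbut-2-enyl)phenyl]-3-{3-(3-methylbut-2-enyl)-4-[(2-methylbut-3-yn-2-yl)oxy]phenyl}prop-2-en-1-one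
Conditions: KOH (50% aq, 10 equiv), EtOH, 0 °C → rt, 48 h; then 1 M HCl, 0 °C, to pH 5
Reagents that add atoms: none
Why: In this Claisen–Schmidt condensation (crossed aldol, E1cB dehydration) the non-enolisable aldehyde gives only the E-enone, strong base holds the product as the open phenoxide so no racemic flavanone builds up, and the ether, alkyne and prenyl groups are base-stable.

Step 5
Reactants: 8 (E)-1-[2,4-dihydroxy-3-(3-methylbut-2-enyl)phenyl]-3-{3-(3-methylbut-2-enyl)-4-[(2-methylbut-3-yn-2-yl)oxy]phenyl}prop-2-en-1-one
Product: 10 (2S)-7-hydroxy-8-(3-methylbut-2-enyl)-2-[2,2-dimethyl-8-(3-methylbut-2-enyl)-2H-chromen-6-yl]chroman-4-one (target), via chromene chalcone 9 (not isolated)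
Conditions: Ph3PAuNTf2 (3 mol %), 2,6-di-tert-butylpyridine (5 mol %), CH2Cl2, 25 °C, 2 h; then, same flask, toluene (5 vol), the N-[3,5-bis(trifluoromethyl)phenyl]thiourea of 9-amino-9-deoxy-epi-quinidine or 9-amino-9-deoxy-epi-quinine (20 mol %, the pseudo-enantiomer that delivers the 2S product), 0 °C → rt, 72 h; filtration through SiO2
Reagents that add atoms: none
Why: Proposed new method: cationic gold(I) activates the terminal alkyne of 8 for 6-endo-dig attack by the only free ortho carbon of ring B (intramolecular hydroarylation of an aryl 1,1-dimethylpropargyl ether, known at room temperature also for para-acyl arenes and helped by the gem-dimethyl effect), which closes the 2H-pyran to 9 under conditions too mild to cyclise the chelated 2'-hydroxyenone, with the hindered pyridine scavenging stray acid that could cyclise the o-prenylphenol; the thiourea added to the same flask then binds and silences the gold, its excess hydrogen-bonds the enone carbonyl, its quinuclidine nitrogen takes up the 2'-OH proton, and the phenol oxygen adds 6-endo-trig to one face of the β-carbon to set C2 as S; the closest known reaction types are the cinchona-thiourea intramolecular oxa-Michael closure of ester-activated 2'-hydroxychalcones to flavanones and of phenol-tethered enones to 2-substituted chromans, and what is new is the unactivated enone, the free 4'-OH and the coupling of both ring closures in one flask.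

## Compound list
1 | 2,4-dihydroxyacetophenone | CC(=O)c1ccc(O)cc1O | starting material
2 | prenyl bromide | CC(C)=CCBr | starting material
3 | 1-[2,4-dihydroxy-3-(3-methylbut-2-enyl)phenyl]ethanone | CC(=O)c1ccc(O)c(CC=C(C)C)c1O | intermediate
4 | 4-hydroxybenzaldehyde | O=Cc1ccc(O)cc1 | starting material
5 | 4-hydroxy-3-(3-methylbut-2-enyl)benzaldehyde | O=Cc1ccc(O)c(CC=C(C)C)c1 | intermediate
6 | 3-chloro-3-methylbut-1-yne | C#CC(C)(C)Cl | starting material
7 | 3-(3-methylbut-2-enyl)-4-[(2-methylbut-3-yn-2-yl)oxy]benzaldehyde | O=Cc1ccc(OC(C)(C)C#C)c(CC=C(C)C)c1 | intermediate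
8 | (E)-2',4'-dihydroxy-3,3'-diprenyl-4-(1,1-dimethylpropargyloxy)chalcone | CC(C)=CCc1cc(/C=C/C(=O)c2ccc(O)c(CC=C(C)C)c2O)ccc1OC(C)(C)C#C | intermediate
9 | (E)-1-[2,4-dihydroxy-3-(3-methylbut-2-enyl)phenyl]-3-[2,2-dimethyl-8-(3-methylbut-2-enyl)-2H-chromen-6-yl]prop-2-en-1-one | CC(C)=CCc1cc(/C=C/C(=O)c2ccc(O)c(CC=C(C)C)c2O)cc2c1OC(C)(C)C=C2 | intermediate (not isolated)
10 | (2S)-7-hydroxy-8-(3-methylbut-2-enyl)-2-[2,2-dimethyl-8-(3-methylbut-2-enyl)-2H-chromen-6-yl]chroman-4-one | CC(C)=CCc1cc([C@@H]2CC(=O)c3ccc(O)c(CC=C(C)C)c3O2)cc2c1OC(C)(C)C=C2 | target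

## Step count and risks
Total steps: 5. Longest linear sequence: 4 (steps 2, 3, 4, 5).

**Risk 1, step 5.**
- The donor-substituted, unactivated enone may close slowly and reversibly, stalling near 70–80% conversion with ee eroding on long exposure.
- Cationic gold could also touch the o-prenylphenol.
- The fallback replaces the asymmetric ring closure by a resolution. It sets out from 8, which is heated in N,N-diethylaniline at 150 °C.
- There the aryl propargyl ether Claisen/[1,5]-H/oxa-6π sequence and the amine-assisted oxa-Michael addition close both rings and give the racemic flavanone F1.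
- This is submitted to transfer-hydrogenative kinetic resolution with [Cp*RhCl((R,R)-TsDPEN)] (1 mol %), HCO2H/Et3N, EtOAc, rt, stopped just past half conversion.
- The 2R ketone is reduced to the cis-(2R,4R)-flavan-4-ol F2. The 2S ketone stays untouched and is separated by chromatography, which is the return to the route at 10.

**Risk 2, step 4.**
- The dianion of 3 is a reluctant enolate precursor, so the condensation may be slow and low-yielding.
- In the fallback the ring-A prenyl group is delivered after the union by a [3,3] shift, from an ether that also masks the 4-OH.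
- It sets out from 1, whose non-chelated 4-OH is alkylated with 6 (K2CO3, KI, CuI, MeCN, 60 °C) to the propargyl ether F3.
- Semi-hydrogenation (H2, Lindlar Pd, quinoline, EtOAc) gives the 1,1-dimethylallyl ether F4.
- Condensation with 7 (KOH, EtOH, rt; only the chelated 2-OH is acidic) gives the bis-ether chalcone F5.
- Heating in o-xylene at 135 °C triggers the aromatic Claisen shift to the chelate-activated C3'. It also triggers the propargyl Claisen/oxa-6π cascade on ring B.
- The product is 9, where the route is rejoined for the thiourea stage of step 5. This detour also makes step 1 unnecessary.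

**Risk 3, step 2.**
- O-prenylation and double C-prenylation compete, and the yield of 5 may be too low to carry material forward.
- The fallback replaces phenoxide C-alkylation by cross-coupling. It sets out from 4, which is iodinated ortho to the hydroxyl group (NIS, AcOH, rt) to 4-hydroxy-3-iodobenzaldehyde F6.
- Stille coupling with tributyl(3-methylbut-2-enyl)stannane (Pd(PPh3)4, DMF, 90 °C) transfers the linear prenyl group and returns to the route at 5.

## Further compounds
F1 | step 5 | racemic 7-hydroxy-8-(3-methylbut-2-enyl)-2-[2,2-dimethyl-8-(3-methylbut-2-enyl)-2H-chromen-6-yl]chroman-4-one | CC(C)=CCc1cc(C2CC(=O)c3ccc(O)c(CC=C(C)C)c3O2)cc2c1OC(C)(C)C=C2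
F2 | step 5 | (2R,4R)-2-[2,2-dimethyl-8-(3-methylbut-2-enyl)-2H-chromen-6-yl]-8-(3-methylbut-2-enyl)chroman-4,7-diol (2,4-cis) | CC(C)=CCc1cc([C@H]2C[C@@H](O)c3ccc(O)c(CC=C(C)C)c3O2)cc2c1OC(C)(C)C=C2
F3 | step 4 | 1-{2-hydroxy-4-[(2-methylbut-3-yn-2-yl)oxy]phenyl}ethanone | CC(=O)c1ccc(OC(C)(C)C#C)cc1O
F4 | step 4 | 1-{2-hydroxy-4-[(2-methylbut-3-en-2-yl)oxy]phenyl}ethanone | CC(=O)c1ccc(OC(C)(C)C=C)cc1O
F5 | step 4 | (E)-1-{2-hydroxy-4-[(2-methylbut-3-en-2-yl)oxy]phenyl}-3-{3-(3-methylbut-2-enyl)-4-[(2-methylbut-3-yn-2-yl)oxy]phenyl}prop-2-en-1-one | C=CC(C)(C)Oc1ccc(C(=O)/C=C/c2ccc(OC(C)(C)C#C)c(CC=C(C)C)c2)c(O)c1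
F6 | step 2 | 4-hydroxy-3-iodobenzaldehyde | O=Cc1ccc(O)c(I)c1
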